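**Plan**

1. Late simplification: the butenolide is carried as a 3-furyl group, the C4 exocyclic methylene as a C4 ketone held as a silyl ether, the 1β-OH/10β-H pair as the syn-hydration product of a C1=C10 alkene, and the 7β,8β-diol as the dihydroxylation product of a C7=C8 alkene.
2. In the resulting ring A/B dienol the C6 carbinol is homoallylic to C1=C10 through quaternary C5 (array O–C6–C5–C10=C1), the retron of a carbonyl-ene reaction. The C5–C6 bond is cut to a (Z)-enal tethered through C9 to C10 of a 2-methylcyclohexene (ring A); its tetrasubstituted C5=C10 alkene is the ene and a C1–H is transferred.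
3. The (Z)-enal comes from an α,β-unsaturated δ-lactone (temporary ring C6–O–C11, closed by metathesis). The C9–C11 bond is cut by allylboration of 2-(furan-3-yl)acetaldehyde with a geometrically defined γ,γ-disubstituted allylboronate, made from a ring A enyne by syn-methylboration and Matteson homologation.
4. Forward order: ring A (from 2-methylcyclohexane-1,3-dione) → enyne → allylboronate → C9/C11 pair → lactone → (Z)-enal → ring B by the ene closure (C5) → C6, then C7/C8 → C1/C10 → C4 methylene → butenolide.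
5. Stereochemistry: C11 and C9 from one chiral phosphoric acid-catalysed allylboration; C5 relayed from C9 in the ene step, reinforced by a temporary 4α-silyloxy centre from a CBS reduction; C6 by Luche reduction; C7/C8 and C1/C10 by attack on the β face, opposite the axial methyls C19 and C20.

Key step: step 14

Remark: clerodane numbering is used (ring A = C1–C5, C10; ring B = C5–C10; side chain C11–C16; C17 on C8, C18 on C4, C19 on C5, C20 on C9); β is the face of H-10 in the target.

**Route**

Step 1
Reactants: 1 2-methylcyclohexane-1,3-dione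
Product: 2 3-bromo-2-methylcyclohex-2-en-1-one
Conditions: PPh3, Br2, Et3N, CH2Cl2, 0 °C to rt
Reagents that add atoms: bromine, BrBr
Why: Vinylogous acid activation; Ph3PBr2 turns the enol oxygen into an oxyphosphonium leaving group that bromide displaces by addition-elimination, giving the β-bromoenone.

Step 2
Reactants: 2 3-bromo-2-methylcyclohex-2-en-1-one; 3 propyne
Product: 4 2-methyl-3-(prop-1-yn-1-yl)cyclohex-2-en-1-one
Conditions: propyne (excess), PdCl2(PPh3)2 (3 mol %), CuI (5 mol %), Et3N, THF, rt
Reagents that add atoms: none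
Why: Sonogashira coupling; the vinylogous acyl bromide adds readily to zerovalent palladium and the copper acetylide of propyne transfers the alkynyl group.

Step 3
Reactants: 4 2-methyl-3-(prop-1-yn-1-yl)cyclohex-2-en-1-one
Product: 5 (R)-2-methyl-3-(prop-1-yn-1-yl)cyclohex-2-en-1-ol
Conditions: (S)-2-methyl-CBS-oxazaborolidine (20 mol %), BH3·SMe2, THF, −30 °C; MeOH quench
Reagents that add atoms: none
Why: Corey-Bakshi-Shibata reduction; the α-branched alkenyl side acts as the large substituent, as aryl does in aryl ketones, so the (S)-catalyst should deliver hydride to give the R carbinol at C4, the helper centre used in step 14.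

Step 4
Reactants: 5 (R)-2-methyl-3-(prop-1-yn-1-yl)cyclohex-2-en-1-ol
Product: 6 (R)-tert-butyldimethyl{[2-methyl-3-(prop-1-yn-1-yl)cyclohex-2-en-1-yl]oxy}silane
Conditions: TBSCl, imidazole, DMF, rt
Reagents that add atoms: tert-butyldimethylsilyl chloride, CC(C)(C)[Si](C)(C)Cl
Why: Imidazole-promoted silylation of a secondary allylic alcohol; the ether masks the future C4 ketone and later shields the α face of ring A.

Step 5
Reactants: 6 (R)-tert-butyldimethyl{[2-methyl-3-(prop-1-yn-1-yl)cyclohex-2-en-1-yl]oxy}silane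
Product: 7 pinacol (Z)-alkenylboronate (boron on C8 cis to the new C20 methyl on C9)
Conditions: CuCl (10 mol %), Xantphos (10 mol %), NaOtBu, B2pin2, MeI, THF, rt
Reagents that add atoms: bis(pinacolato)diboron, CC1(C)OB(OC1(C)C)B1OC(C)(C)C(C)(C)O1; iodomethane, CI
Why: Copper-catalysed carboboration of an alkyne; the copper boryl adds syn with boron on the methyl-bearing carbon and copper beside the conjugating cyclohexenyl group, and methylation of the alkenylcopper with retention fixes the tetrasubstituted alkene geometry.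

Step 6
Reactants: 7 pinacol (Z)-alkenylboronate
Product: 9 pinacol (E)-allylboronate (CH2B trans to the cyclohexenyl group), via lithium chloromethyl boronate complex 8 (not isolated)
Conditions: BrCH2Cl, n-BuLi, THF, −78 °C to rt
Reagents that add atoms: bromochloromethane, ClCBr; n-butyllithium, [Li]CCCC (lithium of 8 only)
Why: Matteson homologation; LiCH2Cl adds to boron and the alkenyl group migrates to carbon with loss of chloride and retention of the alkene geometry.

Step 7
Reactants: 10 2-(furan-3-yl)ethan-1-ol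
Product: 11 2-(furan-3-yl)acetaldehyde
Conditions: Dess-Martin periodinane, NaHCO3, CH2Cl2, 0 °C; used at once
Reagents that add atoms: none
Why: Dess-Martin oxidation of a primary alcohol under buffered conditions that the acid-sensitive furan and the enolisable aldehyde should tolerate.

Step 8
Reactants: 9 pinacol (E)-allylboronate; 11 2-(furan-3-yl)acetaldehyde
Product: 12 (2S,3S)-1-(furan-3-yl)-3,4-dimethyl-3-{(R)-3-[(tert-butyldimethylsilyl)oxy]-2-methylcyclohex-1-en-1-yl}pent-4-en-2-ol
Conditions: (R)-TRIP [(R)-3,3'-bis(2,4,6-triisopropylphenyl)-1,1'-binaphthyl-2,2'-diyl hydrogen phosphate] (10 mol %), 4 Å molecular sieves, toluene, −30 °C to 0 °C; aqueous work-up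
Reagents that add atoms: none
Why: Chiral phosphoric acid-catalysed allylboration through a closed chair transition state; the (R)-catalyst is chosen to direct the boronate to the Re face of the aldehyde (C11 S), and the boronate geometry places the cyclohexenyl group anti and the C20 methyl syn to the new hydroxyl, which sets quaternary C9.

Step 9
Reactants: 12 homoallylic alcohol
Product: 13 acrylate ester of 12
Conditions: acryloyl chloride, iPr2NEt, DMAP (cat.), CH2Cl2, 0 °C
Reagents that add atoms: acryloyl chloride, C=CC(Cl)=O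
Why: DMAP-catalysed acylation of the hindered secondary alcohol; the acrylate supplies C6 and C7 of ring B.

Step 10
Reactants: 13 acrylate ester of 12
Product: 14 (5S,6S)-6-(furan-3-ylmethyl)-4,5-dimethyl-5-{(R)-3-[(tert-butyldimethylsilyl)oxy]-2-methylcyclohex-1-en-1-yl}-5,6-dihydro-2H-pyran-2-one
Conditions: second-generation Hoveyda-Grubbs catalyst (10 mol %), toluene, 90 °C, argon purge
Reagents that add atoms: none
Why: Ring-closing metathesis of the acrylate with the isopropenyl group (its terminal CH2 leaves as ethene); the six-membered lactone enforces the Z geometry of C7=C8, and the tetrasubstituted ring alkene and the furan should not take part.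

Step 11
Reactants: 14 unsaturated δ-lactone
Product: 15 (2Z,4S,5S)-6-(furan-3-yl)-5-hydroxy-N-methoxy-N,3,4-trimethyl-4-{(R)-3-[(tert-butyldimethylsilyl)oxy]-2-methylcyclohex-1-en-1-yl}hex-2-enamide
Conditions: MeNH(OMe)·HCl, Me3Al, CH2Cl2, 0 °C to rt; aqueous Rochelle salt; crude product used directly
Reagents that add atoms: N,O-dimethylhydroxylamine hydrochloride, CNOC.Cl
Why: Weinreb aminolysis of a lactone by the aluminium amide; the fully substituted β-carbon blocks conjugate addition, the Z alkene is kept, and immediate use avoids relactonisation.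

Step 12
Reactants: 15 hydroxy Weinreb amide
Product: 16 C11 isobutyrate of 15
Conditions: isobutyryl chloride, pyridine, DMAP, CH2Cl2, 0 °C to rt
Reagents that add atoms: isobutyryl chloride, CC(C)C(Cl)=O
Why: DMAP-catalysed acylation installs the C11 isobutyrate of the target and removes the hydroxyl that could relactonise.

Step 13
Reactants: 16 C11 isobutyrate of 15
Product: 17 (2S,3S,4Z)-1-(furan-3-yl)-3,4-dimethyl-6-oxo-3-{(R)-3-[(tert-butyldimethylsilyl)oxy]-2-methylcyclohex-1-en-1-yl}hex-4-en-2-yl 2-methylpropanoate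
Conditions: Cp2Zr(H)Cl (1.5 equiv), THF, rt; used at once
Reagents that add atoms: none
Why: Hydrozirconation of the amide carbonyl gives a stable zirconated hemiaminal that releases the aldehyde on work-up, a reduction that should leave the ester and the Z alkene untouched.

Step 14
Reactants: 17 (Z)-enal
Product: 18 ring A/B dienol (18-nor-clerodane core; C1=C10 and C7=C8 alkenes; 4α-OTBS; 5α-methyl; 6β-OH; 9α-methyl; 11S isobutyrate; 3-furyl on C12)
Conditions: Me2AlCl (2 equiv), CH2Cl2 (0.005 M), −78 °C to −40 °C; aqueous Rochelle salt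
Reagents that add atoms: none
Why: Me2AlCl activates the aldehyde and the electron-rich tetrasubstituted C5=C10 alkene of ring A bonds through C5 to C6 while the aluminium-bound oxygen takes a hydrogen from C1, a type 2 intramolecular carbonyl-ene reaction (enophile tethered to the central ene carbon) whose closest models are the Lewis acid-promoted type 2 ene cyclisations of 5-methylhex-5-enals and the ene cyclisation of the (Z)-enal neral to isopiperitenol. Ring B closes by 6-exo-trig attack on the carbonyl carbon with the ene alkene taken into the new ring, through a chair-like array C5–C6–C7–C8–C9–C10; only the Z enal can close, so any E isomer formed under the Lewis acid must return through it. The new quaternary centre C5 is controlled by C9: the chair that keeps the large C11 branch equatorial and puts only the C20 methyl axial, syn to the developing axial C19 methyl, should be preferred, and the pseudoaxial 4α-silyloxy group, which shields the opposite face of C5, reinforces this. C6 should form with its oxygen axial (β), because the oxygen must lie over C10 to reach H-1; this centre is erased and reset in steps 15 and 16, so its configuration is not critical. The step needs bonding at C5 and not at C10, which is secured because closure at C10 would give a strained spiro cyclopentenol with two adjacent quaternary carbons. It also needs hydrogen loss only towards C1, the sole allylic C–H on the C10 side, so that the C1=C10 alkene required for step 20 results.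

Step 15
Reactants: 18 ring A/B dienol
Product: 19 dienone (C6 ketone conjugated with C7=C8)
Conditions: Dess-Martin periodinane, NaHCO3, CH2Cl2, rt
Reagents that add atoms: none
Why: Dess-Martin oxidation of the allylic alcohol removes the C6 centre, so both C6 epimers from step 14 converge.

Step 16
Reactants: 19 dienone
Product: 20 6α-alcohol (C6 epimer of 18)
Conditions: NaBH4, CeCl3·7H2O, MeOH, −78 °C to −20 °C
Reagents that add atoms: none
Why: Luche 1,2-reduction; hydride should arrive along the axial trajectory on the β face, anti to the adjacent axial C19 methyl, giving the equatorial 6α-alcohol.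

Step 17
Reactants: 20 6α-alcohol
Product: 21 6α-acetate
Conditions: Ac2O, pyridine, DMAP, CH2Cl2, rt
Reagents that add atoms: acetic anhydride, CC(=O)OC(C)=O
Why: DMAP-catalysed acetylation of the only free hydroxyl installs the C6 acetate of the target before further hydroxyls appear.

Step 18
Reactants: 21 6α-acetate
Product: 22 7β,8β-diol
Conditions: OsO4 (5 mol %), NMO (1.1 equiv), acetone/H2O, rt
Reagents that add atoms: N-methylmorpholine N-oxide, C[N+]1([O-])CCOCC1; water, O
Why: Upjohn dihydroxylation; OsO4 should add to C7=C8 from the β face, anti to the allylic 6α-acetoxy group and opposite the pseudoaxial C20 and C19 methyls (sets C7 and C8), while the C1=C10 alkene, flanked by two quaternary carbons, and the furan react more slowly.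

Step 19
Reactants: 22 7β,8β-diol
Product: 23 7β-isobutyrate (8β-OH free)
Conditions: isobutyryl chloride, pyridine, DMAP, CH2Cl2, 0 °C to rt
Reagents that add atoms: isobutyryl chloride, CC(C)C(Cl)=O
Why: Selective acylation of the secondary C7 hydroxyl; the tertiary axial C8 hydroxyl beside quaternary C9 should not acylate.

Step 20
Reactants: 23 7β-isobutyrate
Product: 25 1β-alcohol with trans ring fusion (H-10β), via C1 alkylborane 24 (not isolated)
Conditions: BH3·SMe2, THF, 0 °C to rt; then NaBO3·4H2O, THF/H2O, rt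
Reagents that add atoms: borane-dimethyl sulfide, C[S+](C)[BH3-] (boron of 24); sodium perborate, [Na+].[Na+].O[B-]1(O)OO[B-](O)(O)OO1 (oxygen at C1 of 25)
Why: Hydroboration-oxidation; borane should add syn and anti-Markovnikov across C1=C10 from the β face, the α face being closed by the C19 and C20 methyls, so boron goes to C1 and hydrogen to C10, and oxidation with retention gives the 1β-alcohol and the trans decalin.

Step 21
Reactants: 25 1β-alcohol
Product: 26 1β,4α-diol
Conditions: HF·pyridine, pyridine, THF, 0 °C to rt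
Reagents that add atoms: none
Why: Fluoride-mediated silyl ether cleavage under buffered conditions that should spare the three esters and the furan.

Step 22
Reactants: 26 1β,4α-diol
Product: 27 C4 ketone (1β-OH retained)
Conditions: Dess-Martin periodinane (1.1 equiv), NaHCO3, CH2Cl2, 0 °C
Reagents that add atoms: none
Why: Dess-Martin oxidation discriminating on steric grounds; the C1 hydroxyl is crowded by the C11 branch and its carbinol hydrogen lies syn-axial to both the C19 and C20 methyls, whereas the C4 carbinol is an ordinary neopentyl secondary alcohol.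

Step 23
Reactants: 27 C4 ketone
Product: 28 4(18)-methylene compound (3-furyl analogue of the target)
Conditions: Zn, CH2Br2, TiCl4, THF/CH2Cl2, 0 °C to rt
Reagents that add atoms: dibromomethane, BrCBr
Why: Takai-Lombardo methylenation; the zinc-titanium gem-dimetallic reagent methylenates hindered ketones beside quaternary carbons and should not attack the esters or need protection of the hydroxyls.

Step 24
Reactants: 28 4(18)-methylene compound
Product: 30 16-hydroxy-13-en-15,16-olide (hydroxybutenolide as C16 epimers), via furan endoperoxide 29 (not isolated)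
Conditions: O2, visible light, rose bengal (cat.), iPr2NEt, CH2Cl2, −78 °C
Reagents that add atoms: oxygen, O=O
Why: [4+2] addition of singlet oxygen to the furan followed by Kornblum-DeLaMare opening; the hindered base removes the less hindered H-15, so the carbonyl ends at C15, and the 1,1-disubstituted alkene reacts far more slowly with singlet oxygen.

Step 25
Reactants: 30 hydroxybutenolide
Product: 31 CNP0325163.1 (target)
Conditions: NaBH4, EtOH, 0 °C; then 1 M HCl
Reagents that add atoms: none
Why: Borohydride reduction of the lactol carbon C16 (a masked aldehyde) and acid-induced relactonisation give the butenolide, with the acetate and isobutyrates expected to survive at 0 °C.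

**Compound list**

1 | 2-methylcyclohexane-1,3-dione | CC1C(=O)CCCC1=O | starting material
2 | 3-bromo-2-methylcyclohex-2-en-1-one | CC1=C(Br)CCCC1=O | intermediate
3 | propyne | CC#C | starting material
4 | 2-methyl-3-(prop-1-yn-1-yl)cyclohex-2-en-1-one | CC#CC1=C(C)C(=O)CCC1 | intermediate
5 | (R)-2-methyl-3-(prop-1-yn-1-yl)cyclohex-2-en-1-ol | CC#CC1=C(C)[C@H](O)CCC1 | intermediate
6 | (R)-tert-butyldimethyl{[2-methyl-3-(prop-1-yn-1-yl)cyclohex-2-en-1-yl]oxy}silane | CC#CC1=C(C)[C@H](O[Si](C)(C)C(C)(C)C)CCC1 | intermediate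
7 | 2-[(Z)-3-{(R)-3-[(tert-butyldimethylsilyl)oxy]-2-methylcyclohex-1-en-1-yl}but-2-en-2-yl]-4,4,5,5-tetramethyl-1,3,2-dioxaborolane | C/C(B1OC(C)(C)C(C)(C)O1)=C(/C)C1=C(C)[C@H](O[Si](C)(C)C(C)(C)C)CCC1 | intermediate
8 | lithium chloromethyl boronate complex of 7 | [Li+].ClC[B-]1(OC(C)(C)C(C)(C)O1)/C(C)=C(\C)C1=C(C)[C@H](O[Si](C)(C)C(C)(C)C)CCC1 | intermediate (not isolated)
9 | 2-[(E)-2-methyl-3-{(R)-3-[(tert-butyldimethylsilyl)oxy]-2-methylcyclohex-1-en-1-yl}but-2-en-1-yl]-4,4,5,5-tetramethyl-1,3,2-dioxaborolane | CC1(C)OB(C/C(C)=C(\C)C2=C(C)[C@H](O[Si](C)(C)C(C)(C)C)CCC2)OC1(C)C | intermediate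
10 | 2-(furan-3-yl)ethan-1-ol | OCCc1ccoc1 | starting material
11 | 2-(furan-3-yl)acetaldehyde | O=CCc1ccoc1 | intermediate
12 | (2S,3S)-1-(furan-3-yl)-3,4-dimethyl-3-{(R)-3-[(tert-butyldimethylsilyl)oxy]-2-methylcyclohex-1-en-1-yl}pent-4-en-2-ol | C=C(C)[C@@](C)(C1=C(C)[C@H](O[Si](C)(C)C(C)(C)C)CCC1)[C@H](Cc1ccoc1)O | intermediate
13 | acrylate (prop-2-enoate) ester of 12 | C=C(C)[C@@](C)(C1=C(C)[C@H](O[Si](C)(C)C(C)(C)C)CCC1)[C@H](Cc1ccoc1)OC(=O)C=C | intermediate
14 | (5S,6S)-6-(furan-3-ylmethyl)-4,5-dimethyl-5-{(R)-3-[(tert-butyldimethylsilyl)oxy]-2-methylcyclohex-1-en-1-yl}-5,6-dihydro-2H-pyran-2-one | O=C1C=C(C)[C@@](C)(C2=C(C)[C@H](O[Si](C)(C)C(C)(C)C)CCC2)[C@H](Cc2ccoc2)O1 | intermediate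
15 | (2Z,4S,5S)-6-(furan-3-yl)-5-hydroxy-N-methoxy-N,3,4-trimethyl-4-{(R)-3-[(tert-butyldimethylsilyl)oxy]-2-methylcyclohex-1-en-1-yl}hex-2-enamide | CON(C)C(=O)/C=C(/C)[C@@](C)(C1=C(C)[C@H](O[Si](C)(C)C(C)(C)C)CCC1)[C@H](Cc1ccoc1)O | intermediate
16 | 2-methylpropanoate (at the C11 oxygen) of 15 | CON(C)C(=O)/C=C(/C)[C@@](C)(C1=C(C)[C@H](O[Si](C)(C)C(C)(C)C)CCC1)[C@H](Cc1ccoc1)OC(=O)C(C)C | intermediate
17 | (2S,3S,4Z)-1-(furan-3-yl)-3,4-dimethyl-6-oxo-3-{(R)-3-[(tert-butyldimethylsilyl)oxy]-2-methylcyclohex-1-en-1-yl}hex-4-en-2-yl 2-methylpropanoate | O=C/C=C(/C)[C@@](C)(C1=C(C)[C@H](O[Si](C)(C)C(C)(C)C)CCC1)[C@H](Cc1ccoc1)OC(=O)C(C)C | intermediate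
18 | ring A/B dienol: C1=C10 and C7=C8 alkenes, 4α-OTBS, 5α-methyl, 6β-OH, 9α-methyl, (11S)-isobutyryloxy, 12-(furan-3-yl) | CC(C)(C)[Si](C)(C)O[C@@H]1CCC=C2[C@@]1(C)[C@H](O)C=C(C)[C@]2(C)[C@H](Cc1ccoc1)OC(=O)C(C)C | intermediate
19 | dienone: as 18 with a C6 ketone | CC(C)(C)[Si](C)(C)O[C@@H]1CCC=C2[C@@]1(C)C(=O)C=C(C)[C@]2(C)[C@H](Cc1ccoc1)OC(=O)C(C)C | intermediate
20 | 6α-alcohol (C6 epimer of 18) | CC(C)(C)[Si](C)(C)O[C@@H]1CCC=C2[C@@]1(C)[C@@H](O)C=C(C)[C@]2(C)[C@H](Cc1ccoc1)OC(=O)C(C)C | intermediate
21 | 6α-acetate of 20 | CC(C)(C)[Si](C)(C)O[C@@H]1CCC=C2[C@@]1(C)[C@@H](OC(C)=O)C=C(C)[C@]2(C)[C@H](Cc1ccoc1)OC(=O)C(C)C | intermediate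
22 | 6α-acetoxy-7β,8β-diol (C1=C10 alkene retained) | CC(C)(C)[Si](C)(C)O[C@@H]1CCC=C2[C@@]1(C)[C@@H](OC(C)=O)[C@H](O)[C@](C)(O)[C@]2(C)[C@H](Cc1ccoc1)OC(=O)C(C)C | intermediate
23 | 6α-acetoxy-7β-isobutyryloxy-8β-ol | CC(C)(C)[Si](C)(C)O[C@@H]1CCC=C2[C@@]1(C)[C@@H](OC(C)=O)[C@H](OC(=O)C(C)C)[C@](C)(O)[C@]2(C)[C@H](Cc1ccoc1)OC(=O)C(C)C | intermediate
24 | C1β alkylborane (H-10β) derived from 23 | CC(C)(C)[Si](C)(C)O[C@@H]1CC[C@@H]([BH2])[C@H]2[C@@]1(C)[C@@H](OC(C)=O)[C@H](OC(=O)C(C)C)[C@](C)(O)[C@]2(C)[C@H](Cc1ccoc1)OC(=O)C(C)C | intermediate (not isolated)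
25 | 1β-alcohol, trans-decalin, 4α-OTBS | CC(C)(C)[Si](C)(C)O[C@@H]1CC[C@@H](O)[C@H]2[C@@]1(C)[C@@H](OC(C)=O)[C@H](OC(=O)C(C)C)[C@](C)(O)[C@]2(C)[C@H](Cc1ccoc1)OC(=O)C(C)C | intermediate
26 | 1β,4α-diol | O[C@@H]1CC[C@@H](O)[C@H]2[C@@]1(C)[C@@H](OC(C)=O)[C@H](OC(=O)C(C)C)[C@](C)(O)[C@]2(C)[C@H](Cc1ccoc1)OC(=O)C(C)C | intermediate
27 | C4 ketone, 1β-OH | O=C1CC[C@@H](O)[C@H]2[C@@]1(C)[C@@H](OC(C)=O)[C@H](OC(=O)C(C)C)[C@](C)(O)[C@]2(C)[C@H](Cc1ccoc1)OC(=O)C(C)C | intermediate
28 | 4(18)-methylene compound with a 3-furyl group (furan analogue of the target) | C=C1CC[C@@H](O)[C@H]2[C@@]1(C)[C@@H](OC(C)=O)[C@H](OC(=O)C(C)C)[C@](C)(O)[C@]2(C)[C@H](Cc1ccoc1)OC(=O)C(C)C | intermediate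
29 | furan endoperoxide of 28 (2,3,7-trioxabicyclo[2.2.1]hept-5-ene) | C=C1CC[C@@H](O)[C@H]2[C@@]1(C)[C@@H](OC(C)=O)[C@H](OC(=O)C(C)C)[C@](C)(O)[C@]2(C)[C@H](CC1=CC2OOC1O2)OC(=O)C(C)C | intermediate (not isolated)
30 | 16-hydroxy-13-en-15,16-olide (C16 epimers) | C=C1CC[C@@H](O)[C@H]2[C@@]1(C)[C@@H](OC(C)=O)[C@H](OC(=O)C(C)C)[C@](C)(O)[C@]2(C)[C@H](CC1=CC(=O)OC1O)OC(=O)C(C)C | intermediate
31 | CNP0325163.1 | C=C1CC[C@@H](O)[C@H]2[C@@]1(C)[C@@H](OC(C)=O)[C@H](OC(=O)C(C)C)[C@](C)(O)[C@]2(C)[C@H](CC1=CC(=O)OC1)OC(=O)C(C)C | target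

**Step count and risks**

Total steps: 25. Longest linear sequence: 24 (steps 1 to 6 and 8 to 25; step 7 makes the aldehyde partner).

Steps most likely to fail:

1. Step 14 (ene closure). The aluminium-bound conjugated aldehyde may be too weak an enophile for the crowded tetrasubstituted alkene, so that E/Z scrambling, oligomerisation through the furan or closure at C10 compete, and the facial preference at C5 may be modest. The fallback sets out from 17 and comes back at 19. Pinnick oxidation (NaClO2, NaH2PO4, 2-methyl-2-butene, t-BuOH/H2O) should give the (Z)-enoic acid F1. Neutral treatment with 1-chloro-N,N,2-trimethylprop-1-en-1-amine should give the acid chloride F2. SnCl4 in CH2Cl2 at −78 °C should then close ring B by intramolecular acylation of the C5=C10 alkene with loss of H-1, giving dienone 19 directly, so that step 15 is not needed.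

2. Step 10 (ring-closing metathesis). The ruthenium carbene may fail to engage the isopropenyl group beside the quaternary carbon, leaving acrylate homodimerisation as the main pathway. The fallback sets out from 12 and comes back at 14. Esterification with diethylphosphonoacetic acid (DCC, DMAP) should give the phosphonoacetate F3. OsO4 (cat.), NaIO4 and 2,6-lutidine in dioxane/H2O should cleave the only unhindered alkene to the methyl ketone F4. LiCl and iPr2NEt in MeCN should then close the lactone 14 by intramolecular Horner-Wadsworth-Emmons olefination, with the Z geometry fixed by the ring.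

3. Step 22 (selective oxidation). Discrimination between the two secondary hydroxyls may be incomplete, with over-oxidation at C1. The fallback sets out from 23 and comes back at 28. Hydroboration as in step 20 but quenched with pinacol should give the C1 pinacol boronate F5, which masks the hydroxyl as a C–B bond. HF·pyridine should give the 4α-alcohol F6, Dess-Martin periodinane the ketone F7, and Zn/CH2Br2/TiCl4 the methylene compound F8. NaBO3·4H2O should then oxidise the C–B bond with retention to give 28.

Further compounds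
F1 | step 14 | (Z)-enoic acid from 17 (CO2H in place of CHO) | OC(=O)/C=C(/C)[C@@](C)(C1=C(C)[C@H](O[Si](C)(C)C(C)(C)C)CCC1)[C@H](Cc1ccoc1)OC(=O)C(C)C
F2 | step 14 | (Z)-enoyl chloride from F1 | ClC(=O)/C=C(/C)[C@@](C)(C1=C(C)[C@H](O[Si](C)(C)C(C)(C)C)CCC1)[C@H](Cc1ccoc1)OC(=O)C(C)C
F3 | step 10 | diethylphosphonoacetate ester of 12 | C=C(C)[C@@](C)(C1=C(C)[C@H](O[Si](C)(C)C(C)(C)C)CCC1)[C@H](Cc1ccoc1)OC(=O)CP(=O)(OCC)OCC
F4 | step 10 | methyl ketone from F3 (C8 ketone in place of the isopropenyl group) | CC(=O)[C@@](C)(C1=C(C)[C@H](O[Si](C)(C)C(C)(C)C)CCC1)[C@H](Cc1ccoc1)OC(=O)CP(=O)(OCC)OCC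
F5 | step 22 | C1β pinacol boronate, 4α-OTBS, trans-decalin | CC(C)(C)[Si](C)(C)O[C@@H]1CC[C@@H](B3OC(C)(C)C(C)(C)O3)[C@H]2[C@@]1(C)[C@@H](OC(C)=O)[C@H](OC(=O)C(C)C)[C@](C)(O)[C@]2(C)[C@H](Cc1ccoc1)OC(=O)C(C)C
F6 | step 22 | C1β pinacol boronate, 4α-alcohol | O[C@@H]1CC[C@@H](B3OC(C)(C)C(C)(C)O3)[C@H]2[C@@]1(C)[C@@H](OC(C)=O)[C@H](OC(=O)C(C)C)[C@](C)(O)[C@]2(C)[C@H](Cc1ccoc1)OC(=O)C(C)C
F7 | step 22 | C1β pinacol boronate, C4 ketone | O=C1CC[C@@H](B3OC(C)(C)C(C)(C)O3)[C@H]2[C@@]1(C)[C@@H](OC(C)=O)[C@H](OC(=O)C(C)C)[C@](C)(O)[C@]2(C)[C@H](Cc1ccoc1)OC(=O)C(C)C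
F8 | step 22 | C1β pinacol boronate, 4(18)-methylene | C=C1CC[C@@H](B3OC(C)(C)C(C)(C)O3)[C@H]2[C@@]1(C)[C@@H](OC(C)=O)[C@H](OC(=O)C(C)C)[C@](C)(O)[C@]2(C)[C@H](Cc1ccoc1)OC(=O)C(C)C
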